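**Strategy**

Labdane numbering is used for the diterpenoid half (ring B = C5–C6–C7–C8–C9–C10, C17 = exocyclic CH2). Everything rests on the C9–C10 disconnection. The key step exploits the cis-1,3 relationship across ring A between the carboxyl carbon C19 on C4 and quaternary C10: a bridged C19–O–C10 γ-lactone, obtained by protolactonisation of a C5=C10 alkene acid (which also sets C5), is ionised, and C9 of a Z-allylsilane tethered to C5 captures C10 from the face opposite the departing carboxylate. One operation closes ring B, sets C9 and C10, creates the C8=C17 methylene and frees the C19 acid for esterification with silyl-protected cryptomeridiol made from β-eudesmol.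

Key step: step 14

Assumption: in step 1 the ammonium catalyst of the appropriate handedness is taken to deliver the S-ester 2; both enantiomers of the catalyst are commercial, and the facial sense is to be established on the first run.

Remark: eudesmane numbering (C4 carbinol carbon, C10 angular methyl carbon, C11 side-chain carbinol carbon, C15 exocyclic carbon) is used for the sesquiterpenoid half.

**Route**

Step 1
Reactants: 1 tert-butyl 2-oxocyclohexane-1-carboxylate
Product: 2 tert-butyl (1S)-1-methyl-2-oxocyclohexane-1-carboxylate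
Conditions: MeI (3 equiv), CsOH·H2O (1.5 equiv), 4,4-dibutyl-2,6-bis(3,4,5-trifluorophenyl)-4,5-dihydro-3H-dinaphtho[2,1-c:1',2'-e]azepin-4-ium bromide (2 mol %, enantiomer as required for the S-ester 2), toluene, −40 °C
Reagents that add atoms: iodomethane, CI
Why: Phase-transfer-catalysed asymmetric C-alkylation of the β-keto ester enolate, in which the chiral ammonium ion pair shields one enolate face so that MeI sets the quaternary centre that becomes labdane C4.

Step 2
Reactants: 2 tert-butyl (1S)-1-methyl-2-oxocyclohexane-1-carboxylate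
Product: 3 tert-butyl (1S)-1,3-dimethyl-2-oxocyclohexane-1-carboxylate (mixture of C3 epimers)
Conditions: LiN(iPr)2 (1.1 equiv), THF, −78 °C; MeI, −78 → 0 °C
Reagents that add atoms: iodomethane, CI
Why: Kinetic enolate alkylation, regiospecific because the ketone can only enolise away from the quaternary carbon; it installs the future C20 methyl, and the new centre is erased in step 3.

Step 3
Reactants: 3 tert-butyl (1S)-1,3-dimethyl-2-oxocyclohexane-1-carboxylate
Product: 4 tert-butyl (1S)-1,3-dimethyl-2-(trifluoromethanesulfonyloxy)cyclohex-2-ene-1-carboxylate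
Conditions: KN(SiMe3)2 (1.2 equiv), THF, −78 °C; PhNTf2, −78 → 0 °C
Reagents that add atoms: N-phenylbis(trifluoromethanesulfonimide), O=S(=O)(N(c1ccccc1)S(=O)(=O)C(F)(F)F)C(F)(F)F
Why: Enol triflate formation, in which the only possible enolate is O-sulfonylated to give the tetrasubstituted C5=C10 enol triflate regiospecifically.

Step 4
Reactants: 4 tert-butyl (1S)-1,3-dimethyl-2-(trifluoromethanesulfonyloxy)cyclohex-2-ene-1-carboxylate; 5 (4-bromobut-1-yn-1-yl)trimethylsilane
Product: 7 tert-butyl (1S)-1,3-dimethyl-2-[4-(trimethylsilyl)but-3-yn-1-yl]cyclohex-2-ene-1-carboxylate, via alkylzinc bromide 6 (not isolated)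
Conditions: 5, Zn dust, LiCl, THF, 40 °C; then 4, Pd(OAc)2 (5 mol %), SPhos (10 mol %), THF/NMP, 60 °C
Reagents that add atoms: none
Why: Negishi sp2–sp3 cross-coupling of the alkylzinc (from zinc insertion into the bromide) with the hindered enol triflate, which attaches C6–C9 as a silyl-capped butynyl chain and leaves the ester and C4 untouched.

Step 5
Reactants: 7 tert-butyl (1S)-1,3-dimethyl-2-[4-(trimethylsilyl)but-3-yn-1-yl]cyclohex-2-ene-1-carboxylate
Product: 9 (1S,5R,8S)-1,5-dimethyl-8-[4-(trimethylsilyl)but-3-yn-1-yl]-6-oxabicyclo[3.2.1]octan-7-one, via carboxylic acid 8 (not isolated)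
Conditions: CF3CO2H/CH2Cl2 (1:1), 0 °C → rt
Reagents that add atoms: none
Why: Acidolysis of the tert-butyl ester followed by protolactonisation of the β,γ-unsaturated acid, in which Markovnikov protonation at C5 gives the tertiary C10 cation that the C19 carboxyl traps from the face on which C4 holds it; anti addition and reversible ionisation should both place the C5 hydrogen anti to the lactone bridge and the chain equatorial, which sets C5.

Step 6
Reactants: 9 (1S,5R,8S)-1,5-dimethyl-8-[4-(trimethylsilyl)but-3-yn-1-yl]-6-oxabicyclo[3.2.1]octan-7-one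
Product: 10 (1S,5R,8S)-8-(but-3-yn-1-yl)-1,5-dimethyl-6-oxabicyclo[3.2.1]octan-7-one
Conditions: K2CO3 (0.1 equiv), MeOH/THF, 0 °C
Reagents that add atoms: none
Why: Base-catalysed protodesilylation of the alkynylsilane, which the hindered tertiary lactone (neopentylic carbonyl) should survive under catalytic carbonate at low temperature.

Step 7
Reactants: 11 (2E)-3-methylpent-2-en-4-yn-1-ol
Product: 12 tert-butyldimethyl{[(2E)-3-methylpent-2-en-4-yn-1-yl]oxy}silane
Conditions: t-BuMe2SiCl, imidazole, DMF, 0 °C → rt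
Reagents that add atoms: tert-butyldimethylsilyl chloride, CC(C)(C)[Si](C)(C)Cl
Why: Imidazole-mediated silyl ether formation on the primary allylic alcohol, giving a C15 protecting group that tolerates the organometallic and Lewis-acid steps.

Step 8
Reactants: 12 tert-butyldimethyl{[(2E)-3-methylpent-2-en-4-yn-1-yl]oxy}silane
Product: 13 tert-butyldimethyl{[(2E)-3-methylpenta-2,4-dien-1-yl]oxy}silane
Conditions: H2 (1 atm), Pd on CaCO3 poisoned with Pb(OAc)2, quinoline, hexane, rt
Reagents that add atoms: none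
Why: Lindlar semihydrogenation of the terminal alkyne to a vinyl group, which leaves the trisubstituted E-alkene and the silyl ether untouched.

Step 9
Reactants: 13 tert-butyldimethyl{[(2E)-3-methylpenta-2,4-dien-1-yl]oxy}silane
Product: 15 tert-butyl{[(2E)-5-iodo-3-methylpent-2-en-1-yl]oxy}dimethylsilane, via B-alkyl-9-BBN 14 (not isolated)
Conditions: 9-borabicyclo[3.3.1]nonane (9-BBN-H), THF, 0 °C → rt; then NaOMe/MeOH, I2, 0 °C
Reagents that add atoms: iodine, II
Why: Anti-Markovnikov hydroboration of the terminal vinyl group (the trisubstituted alkene is too hindered for 9-BBN-H) followed by base-promoted iodinolysis of the primary B–C bond, which gives the homoallylic iodide with the E-alkene retained.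

Step 10
Reactants: 16 β-eudesmol, 2-[(2R,4aR,8aS)-4a-methyl-8-methylidenedecahydronaphthalen-2-yl]propan-2-ol
Product: 17 triethyl({2-[(2R,4aR,8aS)-4a-methyl-8-methylidenedecahydronaphthalen-2-yl]propan-2-yl}oxy)silane
Conditions: Et3SiOTf, 2,6-lutidine, CH2Cl2, −78 → 0 °C
Reagents that add atoms: triethylsilyl trifluoromethanesulfonate, CC[Si](CC)(CC)OS(=O)(=O)C(F)(F)F
Why: Silyl triflate silylation of the hindered tertiary C11 alcohol, so that only the C4 oxygen made later can be acylated.

Step 11
Reactants: 17 triethyl({2-[(2R,4aR,8aS)-4a-methyl-8-methylidenedecahydronaphthalen-2-yl]propan-2-yl}oxy)silane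
Product: 18 4α,15-epoxy-11-(triethylsilyloxy)eudesmane (spiro-oxirane at C4, oxygen on the α face, trans to the C10 methyl)
Conditions: 3-ClC6H4CO3H, NaHCO3, CH2Cl2, 0 °C
Reagents that add atoms: 3-chloroperoxybenzoic acid, OOC(=O)c1cccc(Cl)c1
Why: Prilezhaev epoxidation of the exocyclic C4=C15 alkene, where the peracid should approach the α (equatorial) face, away from the axial C10 methyl that is 1,3 to C4 on the β face, placing the oxygen α as in cryptomeridiol.

Step 12
Reactants: 18 4α,15-epoxy-11-(triethylsilyloxy)eudesmane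
Product: 19 (1R,4aR,7R,8aR)-1,4a-dimethyl-7-[2-(triethylsilyloxy)propan-2-yl]decahydronaphthalen-1-ol
Conditions: LiAlH4, THF, 0 °C → reflux
Reagents that add atoms: none
Why: SN2 hydride opening of the spiro-epoxide at the unhindered CH2, which leaves the C4–O bond untouched and gives the 4α-tertiary alcohol with the β-methyl; the silyl ether is stable to LiAlH4.

Step 13
Reactants: 10 (1S,5R,8S)-8-(but-3-yn-1-yl)-1,5-dimethyl-6-oxabicyclo[3.2.1]octan-7-one; 15 tert-butyl{[(2E)-5-iodo-3-methylpent-2-en-1-yl]oxy}dimethylsilane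
Product: 21 (1S,5R,8S)-8-[(3Z,7E)-9-(tert-butyldimethylsilyloxy)-7-methyl-3-[(trimethylsilyl)methyl]nona-3,7-dien-1-yl]-1,5-dimethyl-6-oxabicyclo[3.2.1]octan-7-one, via alkenylcopper 20 (not isolated)
Conditions: Me3SiCH2MgCl, CuBr·SMe2, Et2O/Me2S, −40 °C; 10, −40 → −15 °C; then 15, (Me2N)3PO, P(OEt)3, THF, −30 °C → rt
Reagents that add atoms: (trimethylsilyl)methylmagnesium chloride, C[Si](C)(C)C[Mg]Cl
Why: Carbocupration of the terminal alkyne (syn addition, silylmethyl group to the internal carbon) followed by alkylation of the alkenylcopper with retention, so that C11 ends cis to CH2SiMe3 and trans to C7 (Z-allylsilane); organocopper reagents do not attack the lactone or the silyl ether.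

Step 14
Reactants: 21 (1S,5R,8S)-8-[(3Z,7E)-9-(tert-butyldimethylsilyloxy)-7-methyl-3-[(trimethylsilyl)methyl]nona-3,7-dien-1-yl]-1,5-dimethyl-6-oxabicyclo[3.2.1]octan-7-one
Product: 23 (1S,4aR,5S,8aR)-5-[(3E)-5-(tert-butyldimethylsilyloxy)-3-methylpent-3-en-1-yl]-1,4a-dimethyl-6-methylidenedecahydronaphthalene-1-carboxylic acid, via trimethylsilyl ester 22 (not isolated)
Conditions: Me3SiOTf (0.3 equiv), 2,6-di-tert-butyl-4-methylpyridine (0.4 equiv), CH2Cl2, −78 → −30 °C; then aqueous pH 5 buffer
Reagents that add atoms: none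
Why: Proposed new method: Me3SiOTf silylates the lactone carbonyl and the axial tertiary C10–O bond ionises (as the alkyl–oxygen bond of a tert-butyl ester does with silyl triflates) while C9 of the allylsilane attacks C10, and the β-silyl cation at C8 releases Me3Si+, which regenerates the promoter and leaves the C8=C17 methylene and silyl ester 22, hydrolysed on work-up. The closest known reactions are epoxide-initiated, allylsilane-terminated cation–olefin cyclisations, Hosomi–Sakurai tert-alkylation of allylsilanes by tertiary halides, and Friedel–Crafts alkylation of arenes by tertiary γ-lactones with alkyl–oxygen cleavage. Ring B closes in a 6-endo-trig mode with respect to the C8=C9 bond through a chair–chair transition state. C10 is set by inversion, because the bridged lactone holds C19 and the leaving oxygen axial on the β face and C6 equatorial, so C9 can only enter anti to the departing carboxylate, leaving the C20 methyl β and the ring fusion trans; C9 is set by the Z-allylsilane geometry (C11 trans to C7), which places C11 equatorial. The step needs C–C bond formation to outrun proton loss from the C10 cation and protodesilylation, which the tethered six-membered closure, the low temperature and the hindered pyridine (proton scavenger) are meant to secure; the primary allylic silyl ether should not ionise under these conditions.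

Step 15
Reactants: 23 (1S,4aR,5S,8aR)-5-[(3E)-5-(tert-butyldimethylsilyloxy)-3-methylpent-3-en-1-yl]-1,4a-dimethyl-6-methylidenedecahydronaphthalene-1-carboxylic acid; 19 (1R,4aR,7R,8aR)-1,4a-dimethyl-7-[2-(triethylsilyloxy)propan-2-yl]decahydronaphthalen-1-ol
Product: 25 (1R,4aR,7R,8aR)-1,4a-dimethyl-7-[2-(triethylsilyloxy)propan-2-yl]decahydronaphthalen-1-yl (1S,4aR,5S,8aR)-5-[(3E)-5-(tert-butyldimethylsilyloxy)-3-methylpent-3-en-1-yl]-1,4a-dimethyl-6-methylidenedecahydronaphthalene-1-carboxylate, via acid chloride 24 (not isolated)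
Conditions: 23, 1-chloro-N,N,2-trimethylprop-1-en-1-amine, CH2Cl2, 0 °C → rt; then 19, KN(SiMe3)2, THF, 0 → 50 °C
Reagents that add atoms: none
Why: Acyl substitution of the acid chloride (made under neutral conditions with the α-chloroenamine) by the potassium tertiary alkoxide, the usual way to tert-alkyl esters of hindered acids; neither partner can enolise, so all stereocentres including eudesmane C4 are retained.

Step 16
Reactants: 25 the bis-silyl ester from step 15
Product: 26 (1R,4aR,7R,8aR)-7-(2-hydroxypropan-2-yl)-1,4a-dimethyldecahydronaphthalen-1-yl (1S,4aR,5S,8aR)-5-[(3E)-5-hydroxy-3-methylpent-3-en-1-yl]-1,4a-dimethyl-6-methylidenedecahydronaphthalene-1-carboxylate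
Conditions: HF·pyridine, pyridine, THF, 0 °C → rt
Reagents that add atoms: none
Why: Fluoride-mediated cleavage of both silyl ethers, which under pyridine buffering should leave the tert-alkyl ester, the exocyclic alkene and the tertiary alcohol intact.

Step 17
Reactants: 26 the diol ester from step 16
Product: 27 CNP0141048.1, (1R,4aR,7R,8aR)-7-(2-hydroxypropan-2-yl)-1,4a-dimethyldecahydronaphthalen-1-yl (1S,4aR,5S,8aR)-5-[(3E)-5-acetoxy-3-methylpent-3-en-1-yl]-1,4a-dimethyl-6-methylidenedecahydronaphthalene-1-carboxylate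
Conditions: Ac2O, pyridine, CH2Cl2, 0 °C → rt
Reagents that add atoms: acetic anhydride, CC(=O)OC(C)=O
Why: Chemoselective O-acetylation, in which the primary allylic alcohol reacts without an acyl-transfer catalyst while the tertiary C11 alcohol of the eudesmane does not.

**Compound list**

1 | tert-butyl 2-oxocyclohexane-1-carboxylate | O=C1CCCCC1C(=O)OC(C)(C)C | starting material
2 | tert-butyl (1S)-1-methyl-2-oxocyclohexane-1-carboxylate | O=C1CCCC[C@]1(C)C(=O)OC(C)(C)C | intermediate
3 | tert-butyl (1S)-1,3-dimethyl-2-oxocyclohexane-1-carboxylate (C3 epimers) | CC1CCC[C@](C)(C(=O)OC(C)(C)C)C1=O | intermediate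
4 | tert-butyl (1S)-1,3-dimethyl-2-(trifluoromethanesulfonyloxy)cyclohex-2-ene-1-carboxylate | CC1=C(OS(=O)(=O)C(F)(F)F)[C@@](C)(C(=O)OC(C)(C)C)CCC1 | intermediate
5 | (4-bromobut-1-yn-1-yl)trimethylsilane | C[Si](C)(C)C#CCCBr | starting material
6 | [4-(trimethylsilyl)but-3-yn-1-yl]zinc bromide | C[Si](C)(C)C#CCC[Zn]Br | intermediate
7 | tert-butyl (1S)-1,3-dimethyl-2-[4-(trimethylsilyl)but-3-yn-1-yl]cyclohex-2-ene-1-carboxylate | CC1=C(CCC#C[Si](C)(C)C)[C@@](C)(C(=O)OC(C)(C)C)CCC1 | intermediate
8 | (1S)-1,3-dimethyl-2-[4-(trimethylsilyl)but-3-yn-1-yl]cyclohex-2-ene-1-carboxylic acid | CC1=C(CCC#C[Si](C)(C)C)[C@@](C)(C(=O)O)CCC1 | intermediate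
9 | (1S,5R,8S)-1,5-dimethyl-8-[4-(trimethylsilyl)but-3-yn-1-yl]-6-oxabicyclo[3.2.1]octan-7-one | O=C1O[C@]2(C)CCC[C@@]1(C)[C@@H]2CCC#C[Si](C)(C)C | intermediate
10 | (1S,5R,8S)-8-(but-3-yn-1-yl)-1,5-dimethyl-6-oxabicyclo[3.2.1]octan-7-one | O=C1O[C@]2(C)CCC[C@@]1(C)[C@@H]2CCC#C | intermediate
11 | (2E)-3-methylpent-2-en-4-yn-1-ol | C#C/C(C)=C/CO | starting material
12 | tert-butyldimethyl{[(2E)-3-methylpent-2-en-4-yn-1-yl]oxy}silane | C#C/C(C)=C/CO[Si](C)(C)C(C)(C)C | intermediate
13 | tert-butyldimethyl{[(2E)-3-methylpenta-2,4-dien-1-yl]oxy}silane | C=C/C(C)=C/CO[Si](C)(C)C(C)(C)C | intermediate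
14 | 9-[(3E)-5-(tert-butyldimethylsilyloxy)-3-methylpent-3-en-1-yl]-9-borabicyclo[3.3.1]nonane | B1(CC/C(C)=C/CO[Si](C)(C)C(C)(C)C)C2CCCC1CCC2 | intermediate
15 | tert-butyl{[(2E)-5-iodo-3-methylpent-2-en-1-yl]oxy}dimethylsilane | ICC/C(C)=C/CO[Si](C)(C)C(C)(C)C | intermediate
16 | β-eudesmol, 2-[(2R,4aR,8aS)-4a-methyl-8-methylidenedecahydronaphthalen-2-yl]propan-2-ol | C=C1CCC[C@]2(C)CC[C@@H](C(C)(C)O)C[C@H]21 | starting material
17 | triethyl({2-[(2R,4aR,8aS)-4a-methyl-8-methylidenedecahydronaphthalen-2-yl]propan-2-yl}oxy)silane | C=C1CCC[C@]2(C)CC[C@@H](C(C)(C)O[Si](CC)(CC)CC)C[C@H]21 | intermediate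
18 | 4α,15-epoxy-11-(triethylsilyloxy)eudesmane (spiro-oxirane, oxygen α) | O1[C@]2(C1)CCC[C@]3(C)CC[C@@H](C(C)(C)O[Si](CC)(CC)CC)C[C@H]32 | intermediate
19 | (1R,4aR,7R,8aR)-1,4a-dimethyl-7-[2-(triethylsilyloxy)propan-2-yl]decahydronaphthalen-1-ol | O[C@]1(C)CCC[C@]2(C)CC[C@@H](C(C)(C)O[Si](CC)(CC)CC)C[C@H]21 | intermediate
20 | (Z)-alkenylcopper from carbocupration of 10 (Cu on the terminal carbon, cis to CH2SiMe3) | O=C1O[C@]2(C)CCC[C@@]1(C)[C@@H]2CC/C(=C/[Cu])C[Si](C)(C)C | intermediate
21 | (1S,5R,8S)-8-[(3Z,7E)-9-(tert-butyldimethylsilyloxy)-7-methyl-3-[(trimethylsilyl)methyl]nona-3,7-dien-1-yl]-1,5-dimethyl-6-oxabicyclo[3.2.1]octan-7-one | O=C1O[C@]2(C)CCC[C@@]1(C)[C@@H]2CC/C(=C/CC/C(C)=C/CO[Si](C)(C)C(C)(C)C)C[Si](C)(C)C | intermediate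
22 | trimethylsilyl ester of acid 23 | C=C1CC[C@@H]2[C@](C)(CCC[C@]2(C)C(=O)O[Si](C)(C)C)[C@H]1CC/C(C)=C/CO[Si](C)(C)C(C)(C)C | intermediate
23 | (1S,4aR,5S,8aR)-5-[(3E)-5-(tert-butyldimethylsilyloxy)-3-methylpent-3-en-1-yl]-1,4a-dimethyl-6-methylidenedecahydronaphthalene-1-carboxylic acid | C=C1CC[C@@H]2[C@](C)(CCC[C@]2(C)C(=O)O)[C@H]1CC/C(C)=C/CO[Si](C)(C)C(C)(C)C | intermediate
24 | acid chloride of 23 | C=C1CC[C@@H]2[C@](C)(CCC[C@]2(C)C(=O)Cl)[C@H]1CC/C(C)=C/CO[Si](C)(C)C(C)(C)C | intermediate
25 | (1R,4aR,7R,8aR)-1,4a-dimethyl-7-[2-(triethylsilyloxy)propan-2-yl]decahydronaphthalen-1-yl (1S,4aR,5S,8aR)-5-[(3E)-5-(tert-butyldimethylsilyloxy)-3-methylpent-3-en-1-yl]-1,4a-dimethyl-6-methylidenedecahydronaphthalene-1-carboxylate | C=C1CC[C@@H]2[C@](C)(CCC[C@]2(C)C(=O)O[C@]2(C)CCC[C@]3(C)CC[C@@H](C(C)(C)O[Si](CC)(CC)CC)C[C@H]32)[C@H]1CC/C(C)=C/CO[Si](C)(C)C(C)(C)C | intermediate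
26 | (1R,4aR,7R,8aR)-7-(2-hydroxypropan-2-yl)-1,4a-dimethyldecahydronaphthalen-1-yl (1S,4aR,5S,8aR)-5-[(3E)-5-hydroxy-3-methylpent-3-en-1-yl]-1,4a-dimethyl-6-methylidenedecahydronaphthalene-1-carboxylate | C=C1CC[C@@H]2[C@](C)(CCC[C@]2(C)C(=O)O[C@]2(C)CCC[C@]3(C)CC[C@@H](C(C)(C)O)C[C@H]32)[C@H]1CC/C(C)=C/CO | intermediate
27 | CNP0141048.1, (1R,4aR,7R,8aR)-7-(2-hydroxypropan-2-yl)-1,4a-dimethyldecahydronaphthalen-1-yl (1S,4aR,5S,8aR)-5-[(3E)-5-acetoxy-3-methylpent-3-en-1-yl]-1,4a-dimethyl-6-methylidenedecahydronaphthalene-1-carboxylate | C=C1CC[C@@H]2[C@](C)(CCC[C@]2(C)C(=O)O[C@]2(C)CCC[C@]3(C)CC[C@@H](C(C)(C)O)C[C@H]32)[C@H]1CC/C(C)=C/COC(C)=O | target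

**Step count**

Total step count: 17. Longest linear sequence: 11 (steps 1–6 and 13–17).

**Steps most likely to fail**

1. Step 14 (Proposed new method). The ionised lactone may only recombine (ion-pair return), the C10 cation may lose a proton faster than the tethered allylsilane attacks, or traces of acid may protodesilylate the allylsilane. The fallback uses known chemistry and sets out from 21. LiAlH4 (THF, 0 °C) reduces the lactone to the all-cis ring-A diol F1. Ac2O/pyridine acetylates only its primary alcohol and gives the diol monoacetate F2. SnCl4 (CH2Cl2, −78 °C) then ionises the tertiary carbinol in a classical allylsilane-terminated cation–olefin cyclisation (intramolecular Hosomi–Sakurai alkylation) to the bicyclic 19-acetate F3, for which the chair transition state is again expected to give the trans fusion. K2CO3/MeOH gives the 19-alcohol F4, Dess–Martin oxidation gives the 19-aldehyde F5, and Pinnick oxidation (NaClO2, NaH2PO4, 2-methylbut-2-ene) comes back to the route at acid 23.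

2. Step 15. Acyl substitution at the axial, neopentylic carbonyl by the hindered tertiary alkoxide may be too slow, so that the acid chloride is only hydrolysed on work-up. The fallback forms the alkyl–oxygen bond instead of the acyl–oxygen bond and sets out from 19 and 23. Cl3CCN with catalytic KH (Et2O, 0 °C) converts 19 into the tertiary trichloroacetimidate F6. Acid 23 and the trichloroacetimidate F6 in cyclohexane/CH2Cl2 at rt (the acid itself activates the imidate, as with tert-butyl trichloroacetimidate) should give ester 25, where the fallback comes back to the route. Carboxylate capture of the eudesmane C4 cation is expected from the equatorial α face, and elimination of the cation is the price of this variant.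

3. Step 13. Alkylation of the alkenylcopper by the unactivated primary iodide may be slow, so that protonolysis on work-up gives the disubstituted allylsilane without the side chain. The fallback replaces the copper alkylation by a palladium cross-coupling and sets out from 10. The same carbocupration is quenched with I2 (1.0 equiv, −78 °C) to give the Z-alkenyl iodide F7. B-alkyl Suzuki–Miyaura coupling of F7 with borane 14, made from 13 as in step 9 without the iodinolysis (Pd(dppf)Cl2, AsPh3, Cs2CO3, DMF/THF/H2O, rt), comes back to the route at 21.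

**Further compounds**

F1 | step 14 | ring-A diol: 3-(hydroxymethyl)-1,3-dimethyl-2-[(3Z,7E)-9-(tert-butyldimethylsilyloxy)-7-methyl-3-[(trimethylsilyl)methyl]nona-3,7-dien-1-yl]cyclohexan-1-ol, with OH, side chain and CH2OH all cis | OC[C@@]1(C)CCC[C@@](C)(O)[C@H]1CC/C(=C/CC/C(C)=C/CO[Si](C)(C)C(C)(C)C)C[Si](C)(C)C
F2 | step 14 | primary acetate of F1 (tertiary alcohol free) | CC(=O)OC[C@@]1(C)CCC[C@@](C)(O)[C@H]1CC/C(=C/CC/C(C)=C/CO[Si](C)(C)C(C)(C)C)C[Si](C)(C)C
F3 | step 14 | [(1S,4aR,5S,8aR)-5-[(3E)-5-(tert-butyldimethylsilyloxy)-3-methylpent-3-en-1-yl]-1,4a-dimethyl-6-methylidenedecahydronaphthalen-1-yl]methyl acetate | C=C1CC[C@@H]2[C@](C)(CCC[C@]2(C)COC(C)=O)[C@H]1CC/C(C)=C/CO[Si](C)(C)C(C)(C)C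
F4 | step 14 | [(1S,4aR,5S,8aR)-5-[(3E)-5-(tert-butyldimethylsilyloxy)-3-methylpent-3-en-1-yl]-1,4a-dimethyl-6-methylidenedecahydronaphthalen-1-yl]methanol | C=C1CC[C@@H]2[C@](C)(CCC[C@]2(C)CO)[C@H]1CC/C(C)=C/CO[Si](C)(C)C(C)(C)C
F5 | step 14 | (1S,4aR,5S,8aR)-5-[(3E)-5-(tert-butyldimethylsilyloxy)-3-methylpent-3-en-1-yl]-1,4a-dimethyl-6-methylidenedecahydronaphthalene-1-carbaldehyde | C=C1CC[C@@H]2[C@](C)(CCC[C@]2(C)C=O)[C@H]1CC/C(C)=C/CO[Si](C)(C)C(C)(C)C
F6 | step 15 | (1R,4aR,7R,8aR)-1,4a-dimethyl-7-[2-(triethylsilyloxy)propan-2-yl]decahydronaphthalen-1-yl 2,2,2-trichloroacetimidate | N=C(O[C@]1(C)CCC[C@]2(C)CC[C@@H](C(C)(C)O[Si](CC)(CC)CC)C[C@H]21)C(Cl)(Cl)Cl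
F7 | step 13 | (1S,5R,8S)-8-[(3Z)-4-iodo-3-[(trimethylsilyl)methyl]but-3-en-1-yl]-1,5-dimethyl-6-oxabicyclo[3.2.1]octan-7-one | O=C1O[C@]2(C)CCC[C@@]1(C)[C@@H]2CC/C(=C/I)C[Si](C)(C)C
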